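Atoms are numbered in the order of the target SMILES. The route rests on disconnecting C18–C22: the quaternary bridgehead C18 carries methyl C19 and the bond to C22, the imprint of a tertiary radical made by hydrogen-atom transfer to a C18=C19 methylidene and trapped by an acceptor alkene at C22. One iron-hydride operation should therefore form C18–C22, close the seven-membered ring B (C5, C6, C8, C21, C20, C18, C22) and set C18 and C22. Its precursor is a cis-fused pyran–cyclohexane (rings C and A) carrying the exocyclic C18=C19 alkene and, on C8, a triethylsilyloxy group and a Z-enone arm C6(=O)–C5=C22–C23–C24H(OEt)2.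

Key step: step 14

Rings: A = cyclohexane C15–C16–C17–C18–C20–C21; B = carbocycle C5–C6–C8–C21–C20–C18–C22; C = pyran C8–C10–O11–C12–C15–C21.

Remark on the chemistry: a C6 ketone separated from a C22=C23–C24 enal by the C5 methylene would be a vinylogous 1,3-dicarbonyl that enolises and scrambles its alkene, so the acceptor alkene is placed at C5=C22 in conjugation with the C6 ketone and C24 is carried as a diethyl acetal; ring B then closes 7-endo at the same two atoms, and the Z geometry is chosen because it is what relays into the C22 configuration.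

Step 1
Reactants: 1 ethyl 1,4-dioxaspiro[4.5]decane-8-carboxylate
Product: 3 2-(1,4-dioxaspiro[4.5]decan-8-yl)propan-2-ol, via methyl ketone 2 (not isolated)
Conditions: MeMgBr (3 equiv), THF, 0 °C to rt; H2O
Reagents that add atoms: methylmagnesium bromide, C[Mg]Br
Why: Twofold Grignard addition to the ester through ketone 2 gives the tertiary carbinol that becomes C12 with its two methyl groups, the ketal shields the future C18 carbonyl and no stereocentre is formed.

Step 2
Reactants: 3 2-(1,4-dioxaspiro[4.5]decan-8-yl)propan-2-ol; 4 2,3-dibromoprop-1-ene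
Product: 5 8-{2-[(2-bromoprop-2-en-1-yl)oxy]propan-2-yl}-1,4-dioxaspiro[4.5]decane
Conditions: KH, THF, 0 °C; then 4, n-Bu4NI (cat.), 0 °C to rt
Reagents that add atoms: none
Why: Williamson ether synthesis of the potassium tert-alkoxide at the primary allylic bromide of 4 (the vinylic bromide is inert to substitution) installs O11–C10 together with C8 and C6.

Step 3
Reactants: 5 8-{2-[(2-bromoprop-2-en-1-yl)oxy]propan-2-yl}-1,4-dioxaspiro[4.5]decane
Product: 6 4-{2-[(2-bromoprop-2-en-1-yl)oxy]propan-2-yl}cyclohexan-1-one
Conditions: 1 M HCl, THF, rt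
Reagents that add atoms: water, O
Why: Acid-catalysed ketal hydrolysis frees the C18 ketone while the tert-alkyl allyl ether and the vinyl bromide tolerate dilute aqueous acid at room temperature; 6 is achiral, with a mirror plane through C15 and C18.

Step 4
Reactants: 6 4-{2-[(2-bromoprop-2-en-1-yl)oxy]propan-2-yl}cyclohexan-1-one
Product: 8 (R)-{[4-(2-{[2-bromoprop-2-en-1-yl]oxy}propan-2-yl)cyclohex-1-en-1-yl]oxy}trimethylsilane, via lithium enolate 7 (not isolated)
Conditions: lithium (S,S)-bis(1-phenylethyl)amide (from the amine and n-BuLi), TMSCl (internal quench), THF, −100 to −78 °C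
Reagents that add atoms: chlorotrimethylsilane, C[Si](C)(C)Cl
Why: Enantioselective deprotonation of the prochiral 4-substituted cyclohexanone by a C2-symmetric chiral lithium amide removes one of the two enantiotopic α-hydrogens (the one on C20) and so fixes C15 as R; the (S,S)-amide is chosen by analogy with the established sense for 4-tert-butylcyclohexanone, whose CIP ranking parallels this case, and the enantiomeric purity can be raised later by crystallising diol 11.

Step 5
Reactants: 8 (R)-trimethylsilyl enol ether
Product: 9 (R)-4-{2-[(2-bromoprop-2-en-1-yl)oxy]propan-2-yl}cyclohex-2-en-1-one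
Conditions: IBX, 4-methoxypyridine N-oxide, DMSO, rt
Reagents that add atoms: none
Why: Dehydrogenation of the silyl enol ether by the hypervalent iodine oxidant (a metal-free equivalent of the Saegusa–Ito oxidation) puts the alkene at C20=C21 on the side fixed by the enol ether, leaves the vinyl bromide alone and is neutral enough to keep the γ-stereocentre C15.

Step 6
Reactants: 9 (R)-enone
Product: 10 (4aS,8aR)-1,1-dimethyl-4-methylideneoctahydro-6H-isochromen-6-one (cis-fused rings A and C; exocyclic C8=C6; C18 ketone)
Conditions: Pd(OAc)2 (10 mol%), PPh3 (20 mol%), HCO2Na, n-Bu4NCl, DMF, 80 °C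
Reagents that add atoms: none
Why: Intramolecular reductive Heck reaction, in which zerovalent palladium inserts into the C8–Br bond, 6-exo-trig syn-carbopalladation of the enone forms C8–C21 and formate reduces the palladium enolate; the three-atom tether from C15 can reach the neighbouring C21 only on its own face, so the ring fusion is cis (C21 S).

Step 7
Reactants: 10 cis-fused methylidene ketone
Product: 11 (4S,4aS,8aR)-4-hydroxy-4-(hydroxymethyl)-1,1-dimethyloctahydro-6H-isochromen-6-one (4-OH syn to H-4a)
Conditions: OsO4 (2 mol%), NMO, acetone/H2O, rt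
Reagents that add atoms: osmium tetroxide (catalytic oxygen carrier), O=[Os](=O)(=O)=O; N-methylmorpholine N-oxide, C[N+]1([O-])CCOCC1; water, O
Why: Upjohn dihydroxylation, in which OsO4 adds to the exocyclic C8=C6 alkene from the convex face, syn to H21 and away from ring A, so that O9 ends up syn to H21 and C6 on the ring-A side (the target configuration at C8) while the ketone is inert.

Step 8
Reactants: 11 keto diol
Product: 12 (4aS,8aR)-1,1-dimethyl-4-[(triethylsilyl)oxy]-4-{[(triethylsilyl)oxy]methyl}octahydro-6H-isochromen-6-one (C4 as in 11)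
Conditions: TESOTf (2.5 equiv), 2,6-lutidine, CH2Cl2, −78 to 0 °C
Reagents that add atoms: triethylsilyl trifluoromethanesulfonate, CC[Si](CC)(CC)OS(=O)(=O)C(F)(F)F
Why: Silyl ether formation with the silyl triflate and a hindered pyridine base covers the primary and the hindered tertiary hydroxyl alike, so that no free alkoxide can add to the C18 ketone in the next step.

Step 9
Reactants: 12 bis-silyl ether ketone
Product: 13 (4aS,8aR)-1,1-dimethyl-6-methylidene-4-[(triethylsilyl)oxy]-4-{[(triethylsilyl)oxy]methyl}octahydro-1H-isochromene (C4 as in 11)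
Conditions: Ph3PCH3Br, KOt-Bu, THF, 0 °C to rt
Reagents that add atoms: methyltriphenylphosphonium bromide, C[P+](c1ccccc1)(c1ccccc1)c1ccccc1.[Br-]
Why: Wittig methylenation of the unhindered C18 ketone installs C19 as the exocyclic alkene needed for hydrogen-atom transfer, and C21, being β to the carbonyl, cannot epimerise.

Step 10
Reactants: 13 bis-silyl ether diene precursor
Product: 14 (4aS,8aR)-1,1-dimethyl-6-methylidene-4-[(triethylsilyl)oxy]octahydro-1H-isochromene-4-carbaldehyde (silyloxy syn to H-4a)
Conditions: (COCl)2, DMSO, CH2Cl2, −78 to −40 °C; Et3N, −78 °C to rt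
Reagents that add atoms: none
Why: Swern oxidation, whose activated sulfonium species cleaves primary triethylsilyl ethers and oxidises them in the same flask while the tertiary silyl ether stays; aldehyde 14 has no α-hydrogen and cannot epimerise.

Step 11
Reactants: 14 α-silyloxy aldehyde; 15 4,4-diethoxybut-1-yne
Product: 17 5,5-diethoxy-1-[(4aS,8aR)-1,1-dimethyl-6-methylidene-4-(triethylsilyloxy)octahydro-1H-isochromen-4-yl]pent-2-yn-1-ol (both carbinol epimers), via lithium acetylide 16 (not isolated)
Conditions: 15, n-BuLi, THF, −78 °C; then 14, −78 to −40 °C; H2O at −40 °C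
Reagents that add atoms: none
Why: 1,2-Addition of the lithium acetylide to the non-enolisable aldehyde joins C5 to C6 and brings in C22–C24 with C24 already protected; the cold quench avoids migration of the silyl group to the new alkoxide, and the carbinol centre, formed as a mixture, is erased in step 13.

Step 12
Reactants: 17 propargylic alcohol
Product: 18 (Z)-5,5-diethoxy-1-[(4aS,8aR)-1,1-dimethyl-6-methylidene-4-(triethylsilyloxy)octahydro-1H-isochromen-4-yl]pent-2-en-1-ol (both carbinol epimers)
Conditions: H2 (1 atm), Pd/CaCO3 poisoned with Pb(OAc)2 (Lindlar catalyst), quinoline, EtOAc, rt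
Reagents that add atoms: none
Why: Lindlar semihydrogenation adds H2 syn to the alkyne and gives the Z alkene C5=C22, while the 1,1-disubstituted C18=C19 alkene is not reduced on the poisoned catalyst.

Step 13
Reactants: 18 Z-allylic alcohol
Product: 19 (Z)-5,5-diethoxy-1-[(4aS,8aR)-1,1-dimethyl-6-methylidene-4-(triethylsilyloxy)octahydro-1H-isochromen-4-yl]pent-2-en-1-one (precursor of the key step)
Conditions: Dess–Martin periodinane, NaHCO3, CH2Cl2, 0 °C
Reagents that add atoms: none
Why: Dess–Martin oxidation of the allylic alcohol under bicarbonate buffer gives the Z-enone without acid or base that could isomerise it to E or eliminate ethanol from the acetal.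

Step 14
Reactants: 19 Z-enone with exocyclic C18=C19
Product: 20 tricyclic keto acetal (rings A, B and C; C6 ketone; C5 methylene; O9 triethylsilyl ether; C22 bearing 2,2-diethoxyethyl; C8, C15, C18, C21, C22 as in the target)
Conditions: Fe(acac)3 (30 mol%), PhSiH3 (2.5 equiv), Na2HPO4, EtOH (0.02 M), 40 °C
Reagents that add atoms: none
Why: Fe(acac)3 and PhSiH3 in ethanol form an iron hydride that transfers a hydrogen atom to C19 of the electron-rich 1,1-disubstituted alkene; the nucleophilic tertiary C18 radical adds to C22, the β-carbon of the enone, and the α-keto C5 radical is reduced to the iron enolate and protonated by the solvent. This is the intramolecular version of the metal-hydride hydrogen-atom-transfer Giese (reductive olefin) coupling, a reaction type established for joining a quaternary to a tertiary carbon. Ring B closes 7-endo-trig, the polarity-matched mode, since 6-exo attack at C5 would leave an unstabilised secondary radical. C18 is controlled by the tether: the arm hangs from C8, which is 1,3-cis to C18 on ring A, so the new bond can form only on that face and C19 ends up opposite. C22 is controlled by the alkene geometry: with the C6 acyl group axial on the chair pyran and tucked under ring A, ring B closes with C5 on the inner side of C22, and the Z alkene then holds C23 beside C6 and O9 with H22 outward, which is the target configuration (the E isomer would give the epimer through the same ring shape). The step needs hydrogen-atom transfer to the methylidene in preference to the enone, which the polarity of the hydride donor provides, and ring closure faster than Z to E isomerisation, which the short reach between C6 and C18 (1,3-diaxial on ring A) and the mild buffered conditions are meant to secure.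

Step 15
Reactants: 20 tricyclic keto acetal; 21 3-bromo-2-methylprop-1-ene
Product: 23 C5-(2-methylprop-2-en-1-yl) tricyclic keto acetal (C5 side chain trans to the C22 side chain), via lithium enolate 22 (not isolated)
Conditions: LiN(i-Pr)2, THF, −78 °C; then 21, DMPU, −78 to −30 °C
Reagents that add atoms: none
Why: Enolate alkylation, in which the lithium enolate can form only toward C5 (C8 is quaternary) and the allylic bromide attacks anti to the neighbouring C22 side chain, setting C5 trans to it as in the target.

Step 16
Reactants: 23 methallyl ketone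
Product: 25 C5-(2-oxopropyl) tricyclic keto acetal, via diol 24 (not isolated)
Conditions: OsO4 (2 mol%), NaIO4, 2,6-lutidine, dioxane/H2O (3:1), rt
Reagents that add atoms: osmium tetroxide (catalytic oxygen carrier), O=[Os](=O)(=O)=O; sodium periodate, [Na+].[O-]I(=O)(=O)=O; water, O
Why: Lemieux–Johnson oxidation (catalytic dihydroxylation, then periodate cleavage of diol 24) turns the only alkene in the molecule into the C2 methyl ketone, and the lutidine buffer protects the acetal and the silyl ether.

Step 17
Reactants: 25 diketone acetal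
Product: 26 diketo aldehyde (C24 aldehyde; O9 triethylsilyl ether)
Conditions: PPTS (cat.), acetone/H2O (9:1), 40 °C
Reagents that add atoms: water, O
Why: Mild acid-catalysed acetal hydrolysis frees the C24 aldehyde from the acyclic diethyl acetal under conditions that a tertiary triethylsilyl ether survives and that are too weak to epimerise C5.

Step 18
Reactants: 27 3-methylbut-2-enoic acid (2 equiv)
Product: 28 3-methylbut-2-enoic anhydride
Conditions: N,N'-dicyclohexylcarbodiimide (0.5 equiv), CH2Cl2, 0 °C to rt; filtration
Reagents that add atoms: none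
Why: Carbodiimide-mediated dehydration of two molecules of the acid gives the symmetrical anhydride, a milder acyl donor than the acid chloride, which would form a vinylketene with amines.

Step 19
Reactants: 26 diketo aldehyde; 28 3-methylbut-2-enoic anhydride
Product: 29 triethylsilyl ether of the target ((E)-enol ester at C23=C24)
Conditions: Et3N, DMAP, CH2Cl2, rt
Reagents that add atoms: none
Why: Enol ester formation by O-acylation, in which the aldehyde enolate formed reversibly by Et3N is trapped by the acylpyridinium and should favour the less hindered, thermodynamically preferred E isomer; the ketone α-positions are far less acidic and any Z isomer would be removed by chromatography.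

Step 20
Reactants: 29 triethylsilyl ether of the target
Product: 30 CNP0237201.2
Conditions: HF·pyridine, pyridine, THF, 0 °C to rt
Reagents that add atoms: none
Why: Fluoride-mediated desilylation with buffered HF·pyridine removes the tertiary silyl ether without hydrolysing the enol ester or epimerising C5 and delivers the target.

Compound list
1 | ethyl 1,4-dioxaspiro[4.5]decane-8-carboxylate | CCOC(=O)C1CCC2(CC1)OCCO2 | starting material
2 | 1-(1,4-dioxaspiro[4.5]decan-8-yl)ethan-1-one | CC(=O)C1CCC2(CC1)OCCO2 | intermediate (not isolated)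
3 | 2-(1,4-dioxaspiro[4.5]decan-8-yl)propan-2-ol | CC(C)(O)C1CCC2(CC1)OCCO2 | intermediate
4 | 2,3-dibromoprop-1-ene | C=C(Br)CBr | starting material
5 | 8-{2-[(2-bromoprop-2-en-1-yl)oxy]propan-2-yl}-1,4-dioxaspiro[4.5]decane | C=C(Br)COC(C)(C)C1CCC2(CC1)OCCO2 | intermediate
6 | 4-{2-[(2-bromoprop-2-en-1-yl)oxy]propan-2-yl}cyclohexan-1-one | C=C(Br)COC(C)(C)C1CCC(=O)CC1 | intermediate
7 | lithium (R)-4-{2-[(2-bromoprop-2-en-1-yl)oxy]propan-2-yl}cyclohex-1-en-1-olate | C=C(Br)COC(C)(C)[C@@H]1CCC(O[Li])=CC1 | intermediate (not isolated)
8 | (R)-{[4-(2-{[2-bromoprop-2-en-1-yl]oxy}propan-2-yl)cyclohex-1-en-1-yl]oxy}trimethylsilane | C=C(Br)COC(C)(C)[C@@H]1CCC(O[Si](C)(C)C)=CC1 | intermediate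
9 | (R)-4-{2-[(2-bromoprop-2-en-1-yl)oxy]propan-2-yl}cyclohex-2-en-1-one | C=C(Br)COC(C)(C)[C@@H]1CCC(=O)C=C1 | intermediate
10 | (4aS,8aR)-1,1-dimethyl-4-methylideneoctahydro-6H-isochromen-6-one | C=C1COC(C)(C)[C@@H]2CCC(=O)C[C@@H]21 | intermediate
11 | (4S,4aS,8aR)-4-hydroxy-4-(hydroxymethyl)-1,1-dimethyloctahydro-6H-isochromen-6-one | OC[C@]1(O)COC(C)(C)[C@@H]2CCC(=O)C[C@@H]21 | intermediate
12 | (4aS,8aR)-1,1-dimethyl-4-[(triethylsilyl)oxy]-4-{[(triethylsilyl)oxy]methyl}octahydro-6H-isochromen-6-one, C4 as in 11 | CC[Si](CC)(CC)OC[C@]1(O[Si](CC)(CC)CC)COC(C)(C)[C@@H]2CCC(=O)C[C@@H]21 | intermediate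
13 | (4aS,8aR)-1,1-dimethyl-6-methylidene-4-[(triethylsilyl)oxy]-4-{[(triethylsilyl)oxy]methyl}octahydro-1H-isochromene, C4 as in 11 | CC[Si](CC)(CC)OC[C@]1(O[Si](CC)(CC)CC)COC(C)(C)[C@@H]2CCC(=C)C[C@@H]21 | intermediate
14 | (4aS,8aR)-1,1-dimethyl-6-methylidene-4-[(triethylsilyl)oxy]octahydro-1H-isochromene-4-carbaldehyde, silyloxy syn to H-4a | O=C[C@]1(O[Si](CC)(CC)CC)COC(C)(C)[C@@H]2CCC(=C)C[C@@H]21 | intermediate
15 | 4,4-diethoxybut-1-yne | C#CCC(OCC)OCC | starting material
16 | (4,4-diethoxybut-1-yn-1-yl)lithium | [Li]C#CCC(OCC)OCC | intermediate (not isolated)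
17 | 5,5-diethoxy-1-[(4aS,8aR)-1,1-dimethyl-6-methylidene-4-(triethylsilyloxy)octahydro-1H-isochromen-4-yl]pent-2-yn-1-ol, carbinol epimers | CCOC(OCC)CC#CC(O)[C@]1(O[Si](CC)(CC)CC)COC(C)(C)[C@@H]2CCC(=C)C[C@@H]21 | intermediate
18 | (Z)-5,5-diethoxy-1-[(4aS,8aR)-1,1-dimethyl-6-methylidene-4-(triethylsilyloxy)octahydro-1H-isochromen-4-yl]pent-2-en-1-ol, carbinol epimers | CCOC(OCC)C/C=C\C(O)[C@]1(O[Si](CC)(CC)CC)COC(C)(C)[C@@H]2CCC(=C)C[C@@H]21 | intermediate
19 | (Z)-5,5-diethoxy-1-[(4aS,8aR)-1,1-dimethyl-6-methylidene-4-(triethylsilyloxy)octahydro-1H-isochromen-4-yl]pent-2-en-1-one | CCOC(OCC)C/C=C\C(=O)[C@]1(O[Si](CC)(CC)CC)COC(C)(C)[C@@H]2CCC(=C)C[C@@H]21 | intermediate (precursor of the key step)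
20 | tricyclic keto acetal, O9 triethylsilyl ether, C22 bearing 2,2-diethoxyethyl | C1C(=O)[C@]2(O[Si](CC)(CC)CC)COC(C)(C)[C@@H]3CC[C@@](C)(C[C@@H]32)[C@H]1CC(OCC)OCC | intermediate (product of the key step)
21 | 3-bromo-2-methylprop-1-ene | C=C(C)CBr | starting material
22 | lithium C5=C6 enolate of 20 | C1=C(O[Li])[C@]2(O[Si](CC)(CC)CC)COC(C)(C)[C@@H]3CC[C@@](C)(C[C@@H]32)[C@H]1CC(OCC)OCC | intermediate (not isolated)
23 | C5-(2-methylprop-2-en-1-yl) derivative of 20, C5 trans to the C22 chain | C=C(C)C[C@@H]1C(=O)[C@]2(O[Si](CC)(CC)CC)COC(C)(C)[C@@H]3CC[C@@](C)(C[C@@H]32)[C@H]1CC(OCC)OCC | intermediate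
24 | C5-(2,3-dihydroxy-2-methylpropyl) derivative of 20, carbinol epimers | CC(O)(CO)C[C@@H]1C(=O)[C@]2(O[Si](CC)(CC)CC)COC(C)(C)[C@@H]3CC[C@@](C)(C[C@@H]32)[C@H]1CC(OCC)OCC | intermediate (not isolated)
25 | C5-(2-oxopropyl) derivative of 20 | CC(=O)C[C@@H]1C(=O)[C@]2(O[Si](CC)(CC)CC)COC(C)(C)[C@@H]3CC[C@@](C)(C[C@@H]32)[C@H]1CC(OCC)OCC | intermediate
26 | diketo aldehyde, O9 triethylsilyl ether | CC(=O)C[C@@H]1C(=O)[C@]2(O[Si](CC)(CC)CC)COC(C)(C)[C@@H]3CC[C@@](C)(C[C@@H]32)[C@H]1CC=O | intermediate
27 | 3-methylbut-2-enoic acid | CC(C)=CC(=O)O | starting material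
28 | 3-methylbut-2-enoic anhydride | CC(C)=CC(=O)OC(=O)C=C(C)C | intermediate
29 | triethylsilyl ether of the target | CC(=O)C[C@@H]1C(=O)[C@]2(O[Si](CC)(CC)CC)COC(C)(C)[C@@H]3CC[C@@](C)(C[C@@H]32)[C@H]1/C=C/OC(=O)C=C(C)C | intermediate
30 | CNP0237201.2 | CC(=O)C[C@@H]1C(=O)[C@]2(O)COC(C)(C)[C@@H]3CC[C@@](C)(C[C@@H]32)[C@H]1/C=C/OC(=O)C=C(C)C | target

Total step count: 20. Longest linear sequence: 19 (steps 1–17, 19 and 20; step 18 is a one-step side branch).

Steps most likely to fail

Step 14. The Z-enone may isomerise to E by reversible hydrogen-atom or conjugate addition before the ring closes, or the ring may close through another fold, so that C22 forms with the opposite configuration; slow closure would also let plain reduction of C18=C19 compete.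

Step 19. Under the amine base the free aldehyde may condense intramolecularly with the C2 methyl ketone (five-membered aldol closure between C23 and C2 or between C4 and C24) faster than its enol is acylated, and E/Z control may be incomplete. The fallback sets out from 20 and returns at 29; it keeps the methyl ketone masked as an alkyne until the enol ester is in place. C5 is alkylated with propargyl bromide under the conditions of step 15 to give the C5-propargyl keto acetal F1. Acetal hydrolysis as in step 17 gives the alkynyl keto aldehyde F2, which has no second carbonyl within aldol reach. Enol esterification with 28 as in step 19 gives the alkynyl enol ester F3. Gold-catalysed Markovnikov hydration (Ph3PAuNTf2, aqueous dioxane, rt) then unveils the methyl ketone and gives 29.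

Step 6. The palladium enolate may epimerise through its oxygen-bound form and undergo β-hydride elimination to the Heck dienone, or palladium hydride may move the exocyclic C8=C6 alkene into conjugation with O11. The fallback sets out from 9 and returns at 10 without new isolated compounds. The same bond is made by a tin-free radical chain with (Me3Si)3SiH and AIBN in toluene at 80 °C under slow addition: bromine abstraction gives the C8 vinyl radical, which closes 6-exo-trig onto C21 of the enone, and the silane reduces the α-keto radical. No metal hydride is present and the tether again imposes the cis ring fusion.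

Further compounds
F1 | step 19 | C5-(prop-2-yn-1-yl) derivative of 20 | C#CC[C@@H]1C(=O)[C@]2(O[Si](CC)(CC)CC)COC(C)(C)[C@@H]3CC[C@@](C)(C[C@@H]32)[C@H]1CC(OCC)OCC
F2 | step 19 | C5-(prop-2-yn-1-yl) keto aldehyde | C#CC[C@@H]1C(=O)[C@]2(O[Si](CC)(CC)CC)COC(C)(C)[C@@H]3CC[C@@](C)(C[C@@H]32)[C@H]1CC=O
F3 | step 19 | C5-(prop-2-yn-1-yl) (E)-enol 3-methylbut-2-enoate | C#CC[C@@H]1C(=O)[C@]2(O[Si](CC)(CC)CC)COC(C)(C)[C@@H]3CC[C@@](C)(C[C@@H]32)[C@H]1/C=C/OC(=O)C=C(C)C
F0 | step 6 | none | none
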